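**Plan**
1. Retrosynthesis: the four phenols are masked as benzyl ethers and both C4 ketones are taken back to carbinols whose oxygens share one diisopropylsilylene. This bi(flavan-4-ol) is cut at C3–C3' and at both O1–C2 bonds.
2. Enabling feature: at the carbinol level each half is a 4-alkoxystyrene (ring B–C2=C3) whose ring A phenol oxygen O1 can reach C2, and C3/C3' are the two styrene β-carbons. One oxidative tail-to-tail coupling with double phenol capture therefore builds the whole skeleton.
3. Forward: the ring A aldehyde and the ring B alkyne are joined at C3–C4, and two carbinols are tied at silicon. The anodic step then forms C3–C3' first and closes both pyran rings; desilylation, oxidation at C4/C4' and debenzylation finish the route.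
4. Stereochemistry: the R carbinol centre C4 comes from a catalytic asymmetric alkenylzinc addition. In the tethered coupling it fixes C3/C3' (3,4-trans), which fix C2/C2' (2,3-trans) in the chair closures. Oxidation then erases C4/C4' and leaves 2R,3S,2'R,3'S.
5. The silicon tether adds one temporary ring, a 1,3-dioxa-2-silepane that closes with the C3–C3' bond and is removed in step 7.

Key step: step 6

Assumption: 1-(benzyloxy)-4-ethynylbenzene 4 is taken as a purchased compound; flavanone numbering (O1, C2, C3, C4, rings A and B, primes for the second half) is used for all intermediates, open-chain ones included.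

**Step 1**
Reactants: 1 2,4-dihydroxybenzaldehyde
Product: 2 4-(benzyloxy)-2-hydroxybenzaldehyde
Conditions: BnBr (1.05 equiv), NaHCO3, MeCN, 80 °C
Reagents that add atoms: benzyl bromide, BrCc1ccccc1
Why: Williamson etherification goes to the 4-hydroxyl alone, because the 2-hydroxyl is held in a hydrogen bond to the formyl group and the weak base NaHCO3 does not ionise it.

**Step 2**
Reactants: 2 4-(benzyloxy)-2-hydroxybenzaldehyde
Product: 3 2-(allyloxy)-4-(benzyloxy)benzaldehyde
Conditions: allyl bromide, K2CO3, DMF, rt
Reagents that add atoms: allyl bromide, C=CCBr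
Why: Williamson etherification of the remaining phenol with the stronger base K2CO3; the allyl ether is chosen because it can later be removed under neutral conditions beside benzyl and silyl ethers.

**Step 3**
Reactants: 4 1-(benzyloxy)-4-ethynylbenzene; 3 2-(allyloxy)-4-(benzyloxy)benzaldehyde
Product: 7 (R,E)-1-[2-(allyloxy)-4-(benzyloxy)phenyl]-3-[4-(benzyloxy)phenyl]prop-2-en-1-ol, via alkenyl(dicyclohexyl)borane 5 (not isolated), via alkenyl(ethyl)zinc 6 (not isolated)
Conditions: Cy2BH (freshly prepared), toluene, 0 °C to rt; Et2Zn, −78 °C; (+)-MIB (5 mol%), then 3, −20 to 0 °C; aq. NaHCO3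
Reagents that add atoms: none
Why: syn-Hydroboration of the terminal alkyne fixes the E double bond, boron-to-zinc exchange gives the alkenylzinc, and its catalytic asymmetric addition to the aldehyde takes place on the Re face under (+)-MIB, the 3-exo-morpholinoisoborneol enantiomer that directs it there, which sets the R carbinol centre C4.

**Step 4**
Reactants: 7 (R,E)-1-[2-(allyloxy)-4-(benzyloxy)phenyl]-3-[4-(benzyloxy)phenyl]prop-2-en-1-ol (two molecules)
Product: 8 diisopropylbis{[(1R,2E)-1-[2-(allyloxy)-4-(benzyloxy)phenyl]-3-[4-(benzyloxy)phenyl]prop-2-en-1-yl]oxy}silane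
Conditions: iPr2SiCl2 (0.5 equiv), imidazole, DMAP (cat.), DMF, 0 °C to rt
Reagents that add atoms: dichlorodiisopropylsilane, CC(C)[Si](Cl)(Cl)C(C)C
Why: Silyl ether formation at both Si–Cl bonds under basic conditions ties two R units to one silicon without exposing the acid-sensitive carbinol to acid, and since a minor S unit would end in a separable meso-type diastereomer the step should also raise the enantiomeric purity of the C2-symmetric bis-ether.

**Step 5**
Reactants: 8 the bis-allyl ether
Product: 9 diisopropylbis{[(1R,2E)-1-[4-(benzyloxy)-2-hydroxyphenyl]-3-[4-(benzyloxy)phenyl]prop-2-en-1-yl]oxy}silane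
Conditions: Pd(PPh3)4 (5 mol%), morpholine, THF, rt
Reagents that add atoms: none
Why: Tsuji–Trost deallylation: zerovalent palladium ionises the aryl allyl ethers, whose phenoxide is a good leaving group, morpholine takes over the allyl group, and the dialkoxysilane, benzyl ethers and styrenes are inert under these neutral conditions.

**Step 6**
Reactants: 9 the tethered bis-phenol
Product: 10 O4,O4'-diisopropylsilanediyl ether of all-trans (2R,3S,4R,2'R,3'S,4'R)-7,7'-bis(benzyloxy)-2,2'-bis[4-(benzyloxy)phenyl]-3,3'-bichromane-4,4'-diol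
Conditions: RVC (reticulated vitreous carbon) anode, Pt cathode, undivided cell, LiClO4 (0.1 M), 2,6-lutidine/2,6-lutidinium perchlorate buffer, MeCN/CH2Cl2 4:1, 2 mM, 0 °C, potential held at the first anodic wave, ca. 2 F/mol
Reagents that add atoms: none
Why: Proposed new method: removal of one electron from one 4-benzyloxystyrene unit, the most easily oxidised group of 9, should give a radical cation whose β-carbon C3 bonds to C3' of the second styrene held beside it by the silicon tether, after which the C2' benzylic radical gives up a second electron at the anode, each 4-benzyloxybenzyl cation (C2, C2') is captured by its own ring A phenol oxygen, and the lutidine buffer carries the two protons to the cathode, where they leave as H2. The closest known reaction type is the anodic tail-to-tail (β,β') dimerisation of 4-alkoxy-β-alkylstyrenes with capture of both benzylic cations by oxygen nucleophiles, run here within one molecule as in radical-cation couplings of tethered styrenes. The temporary 1,3-dioxa-2-silepane closes by 7-exo attack on the C3'=C2' bond, and each pyran ring closes through a chair by attack of O1 on cationic C2, which is 6-exo with respect to the cation and 6-endo with respect to the former C2=C3 bond. C3 and C3' are set by the R centres C4 and C4', because the one seven-membered transition state with both ring A aryl groups and both styryl termini pseudo-equatorial forms the new bond anti to ring A with H4 eclipsing the alkene and gives 3,4-trans on each side; C2 and C2' are then set by C3 and C3', since ring B takes the equatorial site of the closing chair (2,3-trans). The step needs oxidation of the styrene before the phenol and C–C bonding before O-capture at C3 or loss of H4; the lower oxidation potential of the para-alkoxystyrene, the potential held at its first wave, the high effective molarity of the tethered alkene and the hindered base are meant to secure this, and the β,β' mode is favoured because it alone leaves both charges benzylic and para-oxygen-stabilised.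

**Step 7**
Reactants: 10 the silylene-bridged bi(flavan-4-ol)
Product: 11 (2R,3R,4R,2'R,3'R,4'R)-7,7'-bis(benzyloxy)-2,2'-bis[4-(benzyloxy)phenyl]-[3,3'-bichromane]-4,4'-diol
Conditions: Bu4NF, AcOH (1:1), THF, 0 °C
Reagents that add atoms: none
Why: Fluoride-induced cleavage of both Si–O bonds (desilylation), buffered with acetic acid so that the ionisable C4 carbinols see neither strong base nor acid; no stereocenter is touched, and the C3 descriptor changes only through the CIP ranking.

**Step 8**
Reactants: 11 the diol
Product: 12 (2R,3S,2'R,3'S)-7,7'-bis(benzyloxy)-2,2'-bis[4-(benzyloxy)phenyl]-[3,3'-bichromane]-4,4'-dione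
Conditions: Dess–Martin periodinane, NaHCO3, CH2Cl2, 0 °C to rt
Reagents that add atoms: none
Why: Dess–Martin oxidation of the two secondary benzylic carbinols under bicarbonate buffer removes the C4 centres once they have served; C3 and C3' become enolisable, but their substituents already sit trans to the C2 aryl groups, the favoured arrangement, so equilibration cannot harm them.

**Step 9**
Reactants: 12 the tetra-O-benzyl biflavanone
Product: 13 (2R,3S,2'R,3'S)-7,7'-dihydroxy-2,2'-bis(4-hydroxyphenyl)-[3,3'-bichromane]-4,4'-dione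
Conditions: H2 (1 atm), Pd/C, EtOAc/MeOH, rt
Reagents that add atoms: none
Why: Catalytic hydrogenolysis of the four aryl benzyl ethers should be faster than reduction of the electron-rich aryl ketones or cleavage of the benzylic C2–O1 bonds if the reaction is stopped at full debenzylation, and the neutral medium leaves C2 and C3 untouched.

**Compound list**
1 | 2,4-dihydroxybenzaldehyde | O=Cc1ccc(O)cc1O | starting material
2 | 4-(benzyloxy)-2-hydroxybenzaldehyde | O=Cc1ccc(OCc2ccccc2)cc1O | intermediate
3 | 2-(allyloxy)-4-(benzyloxy)benzaldehyde | O=Cc1ccc(OCc2ccccc2)cc1OCC=C | intermediate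
4 | 1-(benzyloxy)-4-ethynylbenzene | C#Cc1ccc(OCc2ccccc2)cc1 | starting material
5 | (E)-{2-[4-(benzyloxy)phenyl]ethenyl}dicyclohexylborane | C1CCC(CC1)B(/C=C/c1ccc(OCc2ccccc2)cc1)C1CCCCC1 | intermediate (not isolated)
6 | (E)-{2-[4-(benzyloxy)phenyl]ethenyl}(ethyl)zinc | CC[Zn]/C=C/c1ccc(OCc2ccccc2)cc1 | intermediate (not isolated)
7 | (R,E)-1-[2-(allyloxy)-4-(benzyloxy)phenyl]-3-[4-(benzyloxy)phenyl]prop-2-en-1-ol | O[C@H](/C=C/c1ccc(OCc2ccccc2)cc1)c1ccc(OCc2ccccc2)cc1OCC=C | intermediate
8 | diisopropylbis{[(1R,2E)-1-[2-(allyloxy)-4-(benzyloxy)phenyl]-3-[4-(benzyloxy)phenyl]prop-2-en-1-yl]oxy}silane | CC(C)[Si](C(C)C)(O[C@H](/C=C/c1ccc(OCc2ccccc2)cc1)c1ccc(OCc2ccccc2)cc1OCC=C)O[C@H](/C=C/c1ccc(OCc2ccccc2)cc1)c1ccc(OCc2ccccc2)cc1OCC=C | intermediate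
9 | diisopropylbis{[(1R,2E)-1-[4-(benzyloxy)-2-hydroxyphenyl]-3-[4-(benzyloxy)phenyl]prop-2-en-1-yl]oxy}silane (precursor of the key step) | CC(C)[Si](C(C)C)(O[C@H](/C=C/c1ccc(OCc2ccccc2)cc1)c1ccc(OCc2ccccc2)cc1O)O[C@H](/C=C/c1ccc(OCc2ccccc2)cc1)c1ccc(OCc2ccccc2)cc1O | intermediate
10 | O4,O4'-diisopropylsilanediyl ether of all-trans (2R,3S,4R,2'R,3'S,4'R)-7,7'-bis(benzyloxy)-2,2'-bis[4-(benzyloxy)phenyl]-3,3'-bichromane-4,4'-diol; all ring substituents equatorial, dioxasilepane trans-fused to both pyran rings (product of the key step) | CC(C)[Si]4(C(C)C)O[C@H]1c2ccc(OCc3ccccc3)cc2O[C@@H](c2ccc(OCc3ccccc3)cc2)[C@@H]1[C@@H]1[C@@H](O4)c2ccc(OCc3ccccc3)cc2O[C@H]1c1ccc(OCc2ccccc2)cc1 | intermediate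
11 | (2R,3R,4R,2'R,3'R,4'R)-7,7'-bis(benzyloxy)-2,2'-bis[4-(benzyloxy)phenyl]-[3,3'-bichromane]-4,4'-diol (same spatial arrangement as 10) | O[C@H]1c2ccc(OCc3ccccc3)cc2O[C@@H](c2ccc(OCc3ccccc3)cc2)[C@@H]1[C@@H]1[C@@H](O)c2ccc(OCc3ccccc3)cc2O[C@H]1c1ccc(OCc2ccccc2)cc1 | intermediate
12 | (2R,3S,2'R,3'S)-7,7'-bis(benzyloxy)-2,2'-bis[4-(benzyloxy)phenyl]-[3,3'-bichromane]-4,4'-dione | O=C1c2ccc(OCc3ccccc3)cc2O[C@@H](c2ccc(OCc3ccccc3)cc2)[C@@H]1[C@@H]1C(=O)c2ccc(OCc3ccccc3)cc2O[C@H]1c1ccc(OCc2ccccc2)cc1 | intermediate
13 | (2R,3S,2'R,3'S)-7,7'-dihydroxy-2,2'-bis(4-hydroxyphenyl)-[3,3'-bichromane]-4,4'-dione | O=C1c2ccc(O)cc2O[C@@H](c2ccc(O)cc2)[C@@H]1[C@@H]1C(=O)c2ccc(O)cc2O[C@H]1c1ccc(O)cc1 | target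

**Step count**
Total: 9 steps. Longest linear sequence: 9 steps (1 to 13); alkyne 4 enters as a purchased compound in step 3.

**Steps most likely to fail**

Step 6. Several processes could overtake the coupling. The phenol oxygen may add to C3 of the radical cation in a five-membered closure before the C3–C3' bond forms. The radical cation may lose H4 to the base and end as the enone. The phenol may be oxidised in place of the styrene. Anodically formed acid may ionise the C4–O–Si bonds. The fallback uses known chemistry, sets out from 2 and returns at 12; it makes the C3–C3' bond by oxidative coupling of an enol ether. Ethynylmagnesium bromide (2.2 equiv, THF, 0 °C) converts 2 into racemic 1-[4-(benzyloxy)-2-hydroxyphenyl]prop-2-yn-1-ol F1. MnO2 in CH2Cl2 oxidises it to 1-[4-(benzyloxy)-2-hydroxyphenyl]prop-2-yn-1-one F2, which diethylamine in ethanol closes to 7-(benzyloxy)-4H-chromen-4-one F3. Conjugate addition of 4-(benzyloxy)phenylboronic acid under Pd(OCOCF3)2 and the t-BuPyOX enantiomer that leads to the 2R product (NH4PF6, water, 1,2-dichloroethane, 60 °C) gives (R)-7-(benzyloxy)-2-[4-(benzyloxy)phenyl]chroman-4-one F4. Me3SiOTf and Et3N convert it into (R)-7-(benzyloxy)-2-[4-(benzyloxy)phenyl]-4-(trimethylsilyloxy)-2H-chromene F5. Oxidative homocoupling of F5 with Ag2O in DMSO joins two molecules at C3, each new bond trans to its C2 aryl group, and gives 12, from which step 9 follows. In this branch C2 comes from the catalyst and C3 from C2.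

Step 5. Zerovalent palladium may ionise the cinnamyl-type C4–O–Si bonds as well as the aryl allyl ethers, with loss of the tether or allylic scrambling, or the allyl group may be transferred to a carbon of the freed electron-rich phenol. The fallback sets out from 2 and returns at 9; the phenol is carried as a silyl ether and freed without a transition metal. Silylation of 2 (TBSCl, imidazole, DMF) gives 4-(benzyloxy)-2-[(tert-butyldimethylsilyl)oxy]benzaldehyde F6. Alkenylzinc 6, made as in step 3, adds under (+)-MIB catalysis to give (R,E)-1-{4-(benzyloxy)-2-[(tert-butyldimethylsilyl)oxy]phenyl}-3-[4-(benzyloxy)phenyl]prop-2-en-1-ol F7. Two molecules are joined with dichlorodiisopropylsilane as in step 4 to the bis(aryl silyl ether) of 9 F8. Cs2CO3 in DMF/water at rt should cleave only the two aryl silyl ethers, phenoxide being the better leaving group at silicon, and gives 9, which is electrolysed at once.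

Step 3. Facial selectivity at the electron-rich ortho-alkoxy aldehyde may be insufficient, ethyl may be transferred from zinc in competition, or the doubly activated allylic alcohol may ionise during work-up with loss of configuration. The fallback sets out from 3 and 4 and returns at 7. Asymmetric alkynylation of 3 with the zinc acetylide of 4 (Et2Zn, Ti(OiPr)4, the BINOL enantiomer that directs the alkynyl group to the Re face, toluene/CH2Cl2) gives (R)-1-[2-(allyloxy)-4-(benzyloxy)phenyl]-3-[4-(benzyloxy)phenyl]prop-2-yn-1-ol F9. trans-Hydroalumination of this propargylic alcohol with NaAlH2(OCH2CH2OMe)2 in THF at 0 °C, then protonation, gives 7.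

**Further compounds**
F1 | step 6 | racemic 1-[4-(benzyloxy)-2-hydroxyphenyl]prop-2-yn-1-ol | OC(C#C)c1ccc(OCc2ccccc2)cc1O
F2 | step 6 | 1-[4-(benzyloxy)-2-hydroxyphenyl]prop-2-yn-1-one | O=C(C#C)c1ccc(OCc2ccccc2)cc1O
F3 | step 6 | 7-(benzyloxy)-4H-chromen-4-one | O=c1ccoc2cc(OCc3ccccc3)ccc12
F4 | step 6 | (R)-7-(benzyloxy)-2-[4-(benzyloxy)phenyl]chroman-4-one | O=C1C[C@H](c2ccc(OCc3ccccc3)cc2)Oc2cc(OCc3ccccc3)ccc21
F5 | step 6 | (R)-7-(benzyloxy)-2-[4-(benzyloxy)phenyl]-4-(trimethylsilyloxy)-2H-chromene | C[Si](C)(C)OC1=C[C@H](c2ccc(OCc3ccccc3)cc2)Oc2cc(OCc3ccccc3)ccc21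
F6 | step 5 | 4-(benzyloxy)-2-[(tert-butyldimethylsilyl)oxy]benzaldehyde | O=Cc1ccc(OCc2ccccc2)cc1O[Si](C)(C)C(C)(C)C
F7 | step 5 | (R,E)-1-{4-(benzyloxy)-2-[(tert-butyldimethylsilyl)oxy]phenyl}-3-[4-(benzyloxy)phenyl]prop-2-en-1-ol | O[C@H](/C=C/c1ccc(OCc2ccccc2)cc1)c1ccc(OCc2ccccc2)cc1O[Si](C)(C)C(C)(C)C
F8 | step 5 | diisopropylbis{[(1R,2E)-1-{4-(benzyloxy)-2-[(tert-butyldimethylsilyl)oxy]phenyl}-3-[4-(benzyloxy)phenyl]prop-2-en-1-yl]oxy}silane | CC(C)[Si](C(C)C)(O[C@H](/C=C/c1ccc(OCc2ccccc2)cc1)c1ccc(OCc2ccccc2)cc1O[Si](C)(C)C(C)(C)C)O[C@H](/C=C/c1ccc(OCc2ccccc2)cc1)c1ccc(OCc2ccccc2)cc1O[Si](C)(C)C(C)(C)C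
F9 | step 3 | (R)-1-[2-(allyloxy)-4-(benzyloxy)phenyl]-3-[4-(benzyloxy)phenyl]prop-2-yn-1-ol | O[C@H](C#Cc1ccc(OCc2ccccc2)cc1)c1ccc(OCc2ccccc2)cc1OCC=C
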